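# Proposed synthesis of (2S)-6,8-diprenyleriodictyol (15) by enol ether ring-closing metathesis at C3–C4

## Structural features

The target 15 is a flavanone: aromatic ring A (C4a, C5, C6, C7, C8, C8a) is fused to the dihydropyranone ring C (O1, C2, C3, C4, C4a, C8a), and ring C carries the catechol ring B at C2. Ring A is fully substituted, with hydroxyls at C5 and C7 and 3-methylbut-2-enyl chains at C6 and C8, so it offers no aromatic C–H for late functionalisation. C2 is the only stereocentre (S). It is benzylic to an electron-rich arene, bonded to O1, and has no stereogenic neighbour, so its configuration must come from a reagent or catalyst. Three points are fragile: (a) the O1–C2 bond, which lies β to the C4 carbonyl and opens by retro-oxa-Michael reaction under base or hot acid, erasing the configuration; (b) the two trisubstituted alkenes, each ortho to a phenol, which cyclise to 2,2-dimethylchromans in strong acid and exclude hydrogenation and electrophilic oxidants; (c) the catechol, which is oxidised in basic air. The real difficulty is to fix C2 without ever passing through a ring-opened enone or an enolisable β-aryloxy ketone, on a ring A whose O1 is flanked by the C8 chain and the C4a acyl group. The key step uses the fact that O1–C2 is an aryl alkyl ether whose C2 can carry a vinyl group while C4a carries an acetyl group. Once the acetyl group is a silyl enol ether, C3=C4 can be made by alkene metathesis, and C4 keeps its oxidation level as the enol ether of ring C.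

## Logic of the disconnections

**15 ⇒ 13 (through 14).** No skeletal bond is cut. The C4 ketone is rewritten as the C3=C4 silyl enol ether and the four phenols as methoxymethyl acetals. The ketone is what makes O1–C2 labile, so it stays latent to the end, and acetals are the phenol masks that leave under the same mild acid that hydrolyses an enol ether, with no base, hydride or hydrogen. The gain is one final operation. The demand is that C3 protonation and acetal exchange outrun cyclisation of a prenyl chain onto a freed phenol and acid opening of ring C.

**13 ⇒ 12.** The C3=C4 double bond is cut. It is the one bond of ring C whose formation touches neither O1–C2 nor any substituent on C2. The cut opens ring C and leaves an acyclic aryl ether with two CH2= termini. The forward step must close onto a hindered, electron-rich 1,1-disubstituted alkene in the presence of two trisubstituted alkenes, one of which (on C8) could close a seven-membered ring.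

**12 ⇒ 10.** The O–Si bond of the enol ether is cut, so C4 and the carbon lost as ethene come from an acetyl group. The gain is a plain methyl ketone. The demand is enolisation at the methyl group only, under conditions that neither deprotonate C2–H nor ionise O1–C2.

**10 ⇒ 4 + 8.** The O1–C2 bond is cut between the ring A oxygen and the benzylic, allylic carbon. This is the convergent cut: it separates the two aromatic halves and makes the creation of C2 a catalyst-controlled allylic substitution. The forward step must be branched-selective and face-selective, and must work with an aryloxide that is chelated and ortho-disubstituted.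

**4 ⇒ 3 ⇒ 1 + 2.** Two O–CH2 acetal bonds are cut first, then the two aryl–CH2 bonds of the prenyl chains (future C6–C1″ and C8–C1‴). The symmetry of 3 makes its two ortho hydroxyls equivalent, so protecting two of three oxygens leaves exactly the one needed as O1. The forward alkylation of 1 must go on carbon, twice, and stop there.

**8 ⇒ 7 ⇒ 6 ⇒ 5.** The carbonate C–O bond, the two C–H bonds made by reduction and the three O–CH2 acetal bonds are cut in turn. All three carbons of the C2–C3 unit and ring B come from one commercial acid with the E alkene already in place. The forward steps must keep that alkene and the acid-sensitive acetals intact.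

## Other disconnections considered

**Alternative 1:** The cut is at the two aryl–CH2 bonds, C6–C1″ and C8–C1‴, and both chains are traced back to tertiary allyl ethers on O5 and O7.

- Forward step: the catechol-protected 5,7-diol A1 is converted into the bis(2-methylbut-3-en-2-yl) ether A2. Heating A2 causes two aromatic [3,3] shifts, each transposing the allyl unit into a linear prenyl chain, to give A3.
- In favour: ring A is prenylated last and only on carbon, which avoids the unselective phloroglucinolate alkylation of step 1; on this point the alternative is better. C2 can be taken from a flavanone of the chiral pool instead of being made by catalysis, which is also an advantage. The key step needs no reagent and forms two skeletal bonds.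
- Against: O5 of A1 is chelated to C4=O, and a tertiary ether there is hard to make. Each ether would likely cost two operations (alkylation with a 1,1-dimethylpropargyl electrophile, then semi-hydrogenation). The O7 chain can migrate to C6 as well as C8; if it takes C6, the O5 chain can reach C8 only by a Claisen–Cope sequence that delivers the branched 1,1-dimethylallyl isomer. The heat acts on a flavanone whose 5-OH is freed during the reaction, so retro-oxa-Michael opening of ring C and loss of configuration are a real risk. A3 still carries a ketal that cannot be hydrogenolysed beside the prenyl alkenes and needs hotter acid than the acetals of the chosen plan.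
- Comparison: both plans leave O1–C2 untouched in the key step and create no stereocentre there. The alternative is mechanistically simpler (pericyclic, no catalyst) but has a regiochemical problem where the chosen plan has a ring-size problem. The step counts are close if A1 comes from the chiral pool; the alternative is longer if A1 must be made enantiopure.

**Alternative 2:** The cut is at C2–C3. C2 becomes the acetal carbon of the racemic 4-methylidene-1,3-benzodioxine A5, which would come from the benzodioxinone A4 by methylenation of the lactone carbonyl (for example with Cp2TiMe2).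

- Forward step: a chiral 1,1'-bi-2-naphthol-derived N-triflylphosphoramide ionises the acetal of A5 to an O1-aryl oxocarbenium ion and the enol of the 2-acylphenol. Attack of the enol carbon on the oxocarbenium carbon forms C2–C3 and the C4 ketone together and gives A6.
- In favour: ring C and the C2 configuration are created in one catalytic, metal-free event from racemic material, because the acetal stereocentre is erased on ionisation. A6 carries only silyl ethers, which buffered fluoride removes without strong acid near the prenyl groups; this endgame is better than that of the chosen plan.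
- Against: the selectivity must come from an ion pair between a long-lived, catechol-stabilised oxocarbenium ion and the chiral anion, which is loosely held. The same acid can re-ionise O1–C2 of A6 and erode what was gained. The bulky silyl ether at C5 crowds the reacting enol. A4 needs a fully substituted 2,4,6-trihydroxybenzoic acid, which decarboxylates easily and is far less accessible than 1. The enol acetal A5 is very acid-sensitive.
- Comparison: the alternative is the equal of the chosen plan in avoiding an open-chain enone and probably shorter on paper. Mechanistically it puts bond formation and stereocontrol into one step without close precedent on a 5,7-dioxygenated, 6,8-dialkylated ring, whereas the chosen plan separates the two tasks into reactions of established types.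

**Alternative 3:** The cut is at C4a–C5, so ring A is built last on a dihydropyranone that already holds C2.

- Forward step: Mg(OMe)2 chelates the β-dicarbonyl array of A7. The pyranone α-carbon (future C4a) attacks the side-chain methyl ester, methoxide leaves, and the new ring aromatises by enolisation to give A8.
- In favour: the positions of both prenyl groups are fixed earlier by alkylation of 1,3-dicarbonyl carbons in an open chain, so ring A has no C- versus O-alkylation or over-alkylation problem; this is better than step 1 of the chosen plan. C2 could be set by an asymmetric hetero-Diels–Alder reaction of an aldehyde with a 1-alkoxy-3-silyloxybutadiene, a well-established entry to 2-aryl-dihydropyranones. Only two acetals remain to be removed at the end, which is also better.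
- Against: A7 is a polycarbonyl compound that exists as tautomer and epimer mixtures and can cyclise in other ways (O-acylation to a lactone, aldol closure onto the chain ketone). O1–C2 of the dihydropyranone lies β to a vinylogous carbonyl, so the basic magnesium alkoxide can open the ring and racemise C2. Assembly of the chain on the pyranone needs several C–C bond formations in a long linear sequence.
- Comparison: the alternative builds the hexasubstituted benzene de novo and is regiochemically cleaner, while the chosen plan buys ring A as 1 and accepts a poor first step. The alternative's key step is a classical carbonyl condensation with several competing modes, the chosen plan's a single catalytic closure with one competitor. In step economy the chosen plan is clearly shorter.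

Key step: step 8

**Remarks on the design**

- Configuration: C2 has the priority order O1 > aryl > C3 (or vinyl) > H in 10, 12, 13, 14 and 15, so the descriptor stays S along the whole route. No correction to the key-step structures was needed.
- Precursor 12: the tert-butyldimethylsilyl enol ether is kept because it survives chromatography. All four phenols are masked as acetals so that no O–H can protonate the enol ether or bind ruthenium, and because ester or carbonate masks would need base at the flavanone stage. The enol ether is made by kinetic enolisation, not with a silyl triflate, to spare the ionisable O1–C2 ether.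
- Assumption: the iridium–phosphoramidite catalyst is taken to show its usual sense of induction for 1-arylallyl products, so the (Sa,Sc,Sc) ligand is assigned to the S ether. The antipodal ligand would be used if the first batch proved to be R.

## Route

Step 1
Reactants: 1 2,4,6-trihydroxyacetophenone; 2 prenyl bromide (1-bromo-3-methylbut-2-ene)
Product: 3 1-[2,4,6-trihydroxy-3,5-bis(3-methylbut-2-en-1-yl)phenyl]ethan-1-one
Conditions: 2 (2.2 equiv), KOH (10% aq.), 0 °C → rt
Reagents that add atoms: none
Why: Base-mediated C-alkylation of a phloroglucinolate (SN2 on the allylic bromide): in water the phenoxide oxygens are solvated, so ring carbons C3 and C5 of 1 act as the nucleophiles. The reaction is known for acylphloroglucinols; mono-, O- and geminally dialkylated by-products are removed by chromatography.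

Step 2
Reactants: 3 1-[2,4,6-trihydroxy-3,5-bis(3-methylbut-2-en-1-yl)phenyl]ethan-1-one
Product: 4 1-[2-hydroxy-4,6-bis(methoxymethoxy)-3,5-bis(3-methylbut-2-en-1-yl)phenyl]ethan-1-one
Conditions: MOMCl (2.3 equiv), i-Pr2NEt, CH2Cl2, 0 °C → rt
Reagents that add atoms: chloromethyl methyl ether, COCCl
Why: O-alkylation with an α-chloro ether: the para hydroxyl and one of the two equivalent ortho hydroxyls react, while the last one is held in a hydrogen bond to the acetyl oxygen between two ortho substituents and stays free. That free hydroxyl is the future O1.

Step 3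
Reactants: 5 caffeic acid
Product: 6 methoxymethyl (2E)-3-[3,4-bis(methoxymethoxy)phenyl]prop-2-enoate
Conditions: MOMCl (3.6 equiv), i-Pr2NEt, DMF, 0 °C → rt
Reagents that add atoms: chloromethyl methyl ether, COCCl
Why: Exhaustive methoxymethylation of both phenols and of the carboxylate in one operation. The methoxymethyl ester behaves as an ordinary ester towards hydride, so no separate esterification is needed.

Step 4
Reactants: 6 methoxymethyl (2E)-3-[3,4-bis(methoxymethoxy)phenyl]prop-2-enoate
Product: 7 (2E)-3-[3,4-bis(methoxymethoxy)phenyl]prop-2-en-1-ol
Conditions: i-Bu2AlH (3.5 equiv), CH2Cl2, −78 → 0 °C; aq. potassium sodium tartrate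
Reagents that add atoms: none
Why: 1,2-Reduction of an α,β-unsaturated ester to the allylic alcohol by i-Bu2AlH at low temperature. The E alkene and the aryl acetals are inert, and the alkoxy part of the ester leaves as methoxymethanol.

Step 5
Reactants: 7 (2E)-3-[3,4-bis(methoxymethoxy)phenyl]prop-2-en-1-ol
Product: 8 (2E)-3-[3,4-bis(methoxymethoxy)phenyl]prop-2-en-1-yl methyl carbonate
Conditions: ClCO2Me, pyridine, CH2Cl2, 0 °C; chromatography on Et3N-treated silica
Reagents that add atoms: methyl chloroformate, COC(=O)Cl
Why: Acylation of the primary allylic alcohol with a chloroformate. The methyl carbonate is the leaving group that iridium ionises, and it breaks down irreversibly to CO2 and methoxide.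

Step 6
Reactants: 4 1-[2-hydroxy-4,6-bis(methoxymethoxy)-3,5-bis(3-methylbut-2-en-1-yl)phenyl]ethan-1-one; 8 (2E)-3-[3,4-bis(methoxymethoxy)phenyl]prop-2-en-1-yl methyl carbonate
Product: 10 1-[2-{[(1S)-1-[3,4-bis(methoxymethoxy)phenyl]prop-2-en-1-yl]oxy}-4,6-bis(methoxymethoxy)-3,5-bis(3-methylbut-2-en-1-yl)phenyl]ethan-1-one, via lithium aryloxide 9 (not isolated)
Conditions: LiN(SiMe3)2 (1.0 equiv), THF, 0 °C; then 8 (1.2 equiv), [Ir(cod)Cl]2 (2 mol%, monovalent iridium), (Sa,Sc,Sc)-phosphoramidite from 1,1'-bi-2-naphthol and bis(1-phenylethyl)amine (4 mol%), activated with n-PrNH2, THF, 25–40 °C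
Reagents that add atoms: none
Why: Iridium-catalysed asymmetric allylic etherification with an aryloxide: the cyclometallated iridium–phosphoramidite complex ionises 8 to an allyl complex of trivalent iridium, and aryloxide 9 attacks the aryl-bearing terminus on the face away from the metal, giving the branched ether. The chiral ligand decides which face of the allyl unit is bound and so sets C2 as S. The reaction is stopped at full conversion so that the catalyst does not re-ionise the electron-rich ether.

Step 7
Reactants: 10 1-[2-{[(1S)-1-[3,4-bis(methoxymethoxy)phenyl]prop-2-en-1-yl]oxy}-4,6-bis(methoxymethoxy)-3,5-bis(3-methylbut-2-en-1-yl)phenyl]ethan-1-one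
Product: 12 tert-butyl{[1-(2-{[(1S)-1-[3,4-bis(methoxymethoxy)phenyl]prop-2-en-1-yl]oxy}-4,6-bis(methoxymethoxy)-3,5-bis(3-methylbut-2-en-1-yl)phenyl)ethenyl]oxy}dimethylsilane, via potassium enolate 11 (not isolated)
Conditions: KN(SiMe3)2 (1.1 equiv), THF, −78 °C; TBSCl (1.3 equiv), −78 → 0 °C
Reagents that add atoms: tert-butyldimethylsilyl chloride, CC(C)(C)[Si](C)(C)Cl
Why: Kinetic enolisation of the methyl ketone, by far the most acidic C–H, with a hindered amide base, followed by O-silylation of the potassium enolate. This avoids silyl triflates, which would act as Lewis acids on the ionisable O1–C2 ether and on the aryl acetals. At −78 °C with one equivalent of base the C2–H is not touched, so the configuration is kept.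

Step 8
Reactants: 12 tert-butyl{[1-(2-{[(1S)-1-[3,4-bis(methoxymethoxy)phenyl]prop-2-en-1-yl]oxy}-4,6-bis(methoxymethoxy)-3,5-bis(3-methylbut-2-en-1-yl)phenyl)ethenyl]oxy}dimethylsilane
Product: 13 (2S)-2-[3,4-bis(methoxymethoxy)phenyl]-4-[(tert-butyldimethylsilyl)oxy]-5,7-bis(methoxymethoxy)-6,8-bis(3-methylbut-2-en-1-yl)-2H-chromene
Conditions: (H2IMes)(PCy3)Cl2Ru=CHPh (second-generation Grubbs catalyst, 7 mol%), degassed PhMe (0.005 M), 60 °C, slow Ar purge
Reagents that add atoms: none
Why: Ring-closing alkene metathesis by the metallacyclobutane mechanism: after loss of PCy3 the benzylidene exchanges with the vinyl group on C2, the only monosubstituted alkene, to give a ruthenium alkylidene at the future C3. This alkylidene adds across the 1,1-disubstituted silyl enol ether with the unsubstituted CH2 next to ruthenium, and cycloreversion forms C3=C4 and a ruthenium methylidene, so the acetophenone methyl carbon and the vinyl terminus leave together as ethene. The closest known reaction type is the ring-closing metathesis of a terminal alkene with a silyl enol ether, which gives five- to seven-membered cyclic silyl enol ethers, benzo-fused 4-silyloxy heterocycles included, with this catalyst. Ring C closes as a six-membered ring with both carbons of the new double bond in the ring (endocyclic C3=C4), from a chain whose other four atoms C2, O1, C8a and C4a are already joined. No stereocentre is formed; the four bonds at C2 take no part in the catalytic cycle and the medium is neutral and aprotic, so the S configuration from step 6 is carried through. The selectivity needed is six-ring closure onto the enol ether over seven-ring closure onto the trisubstituted C8 prenyl alkene, which would expel 2-methylpropene. The substrate secures it because the six-membered closure is entropically favoured, because the enol ether offers an unsubstituted carbon to the metal whereas the prenyl group would have to place its CMe2 carbon there, and because the C6 prenyl group cannot reach the alkylidene. High dilution and the argon purge suppress intermolecular metathesis and remove ethene.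

Step 9
Reactants: 13 (2S)-2-[3,4-bis(methoxymethoxy)phenyl]-4-[(tert-butyldimethylsilyl)oxy]-5,7-bis(methoxymethoxy)-6,8-bis(3-methylbut-2-en-1-yl)-2H-chromene
Product: 15 (2S)-2-(3,4-dihydroxyphenyl)-5,7-dihydroxy-6,8-bis(3-methylbut-2-en-1-yl)-2,3-dihydro-4H-chromen-4-one, via tetrakis(methoxymethyl) flavanone 14 (not isolated)
Conditions: HCl (ca. 1 M) in MeOH, 0 °C, then 40 °C; NaHCO3
Reagents that add atoms: none
Why: Acid hydrolysis of a silyl enol ether followed by acetal exchange: at 0 °C C3 is protonated and methanol takes the silyl group from the oxocarbenium ion, giving ketone 14 without breaking any bond to C2. On warming, the four methoxymethyl ethers are exchanged into dimethoxymethane and the free phenols. Acid strength and temperature are kept low because the prenyl chains can cyclise onto the freed ortho phenols and hot acid can open O1–C2 through the protonated ketone.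

## Compound list

1 | 2,4,6-trihydroxyacetophenone | CC(=O)c1c(O)cc(O)cc1O | starting material
2 | prenyl bromide (1-bromo-3-methylbut-2-ene) | CC(C)=CCBr | starting material
3 | 1-[2,4,6-trihydroxy-3,5-bis(3-methylbut-2-en-1-yl)phenyl]ethan-1-one | CC(=O)c1c(O)c(CC=C(C)C)c(O)c(CC=C(C)C)c1O | intermediate
4 | 1-[2-hydroxy-4,6-bis(methoxymethoxy)-3,5-bis(3-methylbut-2-en-1-yl)phenyl]ethan-1-one | CC(=O)c1c(O)c(CC=C(C)C)c(OCOC)c(CC=C(C)C)c1OCOC | intermediate
5 | caffeic acid | O=C(O)/C=C/c1ccc(O)c(O)c1 | starting material
6 | methoxymethyl (2E)-3-[3,4-bis(methoxymethoxy)phenyl]prop-2-enoate | COCOC(=O)/C=C/c1ccc(OCOC)c(OCOC)c1 | intermediate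
7 | (2E)-3-[3,4-bis(methoxymethoxy)phenyl]prop-2-en-1-ol | OC/C=C/c1ccc(OCOC)c(OCOC)c1 | intermediate
8 | (2E)-3-[3,4-bis(methoxymethoxy)phenyl]prop-2-en-1-yl methyl carbonate | COC(=O)OC/C=C/c1ccc(OCOC)c(OCOC)c1 | intermediate
9 | lithium 2-acetyl-3,5-bis(methoxymethoxy)-4,6-bis(3-methylbut-2-en-1-yl)phenolate | CC(=O)c1c([O-])c(CC=C(C)C)c(OCOC)c(CC=C(C)C)c1OCOC.[Li+] | intermediate
10 | 1-[2-{[(1S)-1-[3,4-bis(methoxymethoxy)phenyl]prop-2-en-1-yl]oxy}-4,6-bis(methoxymethoxy)-3,5-bis(3-methylbut-2-en-1-yl)phenyl]ethan-1-one | C=C[C@@H](c1ccc(OCOC)c(OCOC)c1)Oc1c(CC=C(C)C)c(OCOC)c(CC=C(C)C)c(OCOC)c1C(C)=O | intermediate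
11 | potassium 1-(2-{[(1S)-1-[3,4-bis(methoxymethoxy)phenyl]prop-2-en-1-yl]oxy}-4,6-bis(methoxymethoxy)-3,5-bis(3-methylbut-2-en-1-yl)phenyl)ethen-1-olate | C=C[C@@H](c1ccc(OCOC)c(OCOC)c1)Oc1c(CC=C(C)C)c(OCOC)c(CC=C(C)C)c(OCOC)c1C(=C)[O-].[K+] | intermediate
12 | tert-butyl{[1-(2-{[(1S)-1-[3,4-bis(methoxymethoxy)phenyl]prop-2-en-1-yl]oxy}-4,6-bis(methoxymethoxy)-3,5-bis(3-methylbut-2-en-1-yl)phenyl)ethenyl]oxy}dimethylsilane | C=C[C@@H](c1ccc(OCOC)c(OCOC)c1)Oc1c(CC=C(C)C)c(OCOC)c(CC=C(C)C)c(OCOC)c1C(=C)O[Si](C)(C)C(C)(C)C | intermediate
13 | (2S)-2-[3,4-bis(methoxymethoxy)phenyl]-4-[(tert-butyldimethylsilyl)oxy]-5,7-bis(methoxymethoxy)-6,8-bis(3-methylbut-2-en-1-yl)-2H-chromene | CC(C)=CCc1c(OCOC)c(CC=C(C)C)c2c(c1OCOC)C(O[Si](C)(C)C(C)(C)C)=C[C@@H](c1ccc(OCOC)c(OCOC)c1)O2 | intermediate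
14 | (2S)-2-[3,4-bis(methoxymethoxy)phenyl]-5,7-bis(methoxymethoxy)-6,8-bis(3-methylbut-2-en-1-yl)-2,3-dihydro-4H-chromen-4-one | CC(C)=CCc1c(OCOC)c(CC=C(C)C)c2c(c1OCOC)C(=O)C[C@@H](c1ccc(OCOC)c(OCOC)c1)O2 | intermediate
15 | (2S)-2-(3,4-dihydroxyphenyl)-5,7-dihydroxy-6,8-bis(3-methylbut-2-en-1-yl)-2,3-dihydro-4H-chromen-4-one (6,8-diprenyleriodictyol) | CC(C)=CCc1c(O)c(CC=C(C)C)c2c(c1O)C(=O)C[C@@H](c1ccc(O)c(O)c1)O2 | target

## Step count and least certain steps

Total: 9 steps. Longest linear sequence: 7 steps (5 → 6 → 7 → 8 → 10 → 12 → 13 → 15; steps 3 to 9). The ring A branch (steps 1 and 2) joins at step 6.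

**Step 8 (key step).** The most likely fault is competing closure of the ruthenium alkylidene onto the C8 prenyl alkene, giving a seven-membered ring with loss of 2-methylpropene. Slow turnover at the crowded, electron-rich enol ether could also let the catalyst decay before ring C closes. The fallback leaves metathesis altogether; it sets out from 4 and comes back at 14.

- 4 is condensed with N,N-dimethylformamide dimethyl acetal (PhMe, 90 °C) to the enaminone (2E)-3-(dimethylamino)-1-[2-hydroxy-4,6-bis(methoxymethoxy)-3,5-bis(3-methylbut-2-en-1-yl)phenyl]prop-2-en-1-one F1.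
- F1 is closed with AcOH in CH2Cl2 to the chromone 5,7-bis(methoxymethoxy)-6,8-bis(3-methylbut-2-en-1-yl)-4H-chromen-4-one F2.
- The aryl donor comes from commercial 4-bromocatechol: MOMCl and i-Pr2NEt give 4-bromo-1,2-bis(methoxymethoxy)benzene F3; bromine–lithium exchange (n-BuLi, THF, −78 °C), B(Oi-Pr)3 and a buffered aqueous work-up give [3,4-bis(methoxymethoxy)phenyl]boronic acid F4.
- Asymmetric conjugate addition of F4 to F2 under Pd(OCOCF3)2 (divalent palladium) and a chiral tert-butyl pyridine–oxazoline ligand (NH4PF6, ClCH2CH2Cl/H2O, 60 °C; ligand antipode chosen for S) should give 14.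
- 14 is then taken through the conditions of step 9 to 15.

**Step 6.** Attack of the chelated, doubly ortho-substituted aryloxide on the allyl complex may be slow. The catalyst may also re-ionise the branched, electron-rich ether, which would lower the enantiomeric purity and let the material drift to the linear isomer. The fallback sets the stereocentre with a small oxygen nucleophile and forms O1–C2 by inversion; it sets out from 8 (with 4) and comes back at 10.

- 8 is substituted with KOSiEt3 under [Ir(cod)Cl]2 and the antipodal (Ra,Rc,Rc) ligand (CH2Cl2, rt) to give triethyl{[(1R)-1-[3,4-bis(methoxymethoxy)phenyl]prop-2-en-1-yl]oxy}silane F5.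
- n-Bu4NF (THF, 0 °C) frees (1R)-1-[3,4-bis(methoxymethoxy)phenyl]prop-2-en-1-ol F6.
- Mitsunobu reaction of F6 with 4 (PPh3, diisopropyl azodicarboxylate, PhMe, −20 → 0 °C) should give 10 by SN2 inversion. The non-polar solvent and low temperature are meant to hold back ionisation and allylic transposition.

**Step 9.** Under protic acid a prenyl chain may cyclise onto a freed neighbouring phenol, HCl or methanol may add to the alkenes, and ring C may open through the protonated ketone with erosion of configuration at C2. The fallback separates the two deprotections and avoids Brønsted acid for the acetals; it sets out from 13 and comes back at 15.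

- n-Bu4NF buffered with AcOH (THF, 0 °C) cleaves the silyl enol ether, and 14 is isolated.
- Me3SiOTf and 2,2'-bipyridyl (CH2Cl2, 0 °C → rt) convert the four aryl methoxymethyl ethers into trimethylsilyl ethers, giving (2S)-2-[3,4-bis(trimethylsilyloxy)phenyl]-6,8-bis(3-methylbut-2-en-1-yl)-5,7-bis(trimethylsilyloxy)-2,3-dihydro-4H-chromen-4-one F7.
- Addition of water at rt hydrolyses F7 to 15.

**Step 1.** Alkylation of the phloroglucinolate may run on (geminal dialkylation with loss of aromaticity) or stop short (mono-alkylation), and some O-alkylation is expected, so the yield of 3 will be modest. The fallback changes the polarity of the reaction; it sets out from 1 and comes back at 3. Friedel–Crafts prenylation of neutral 1 with 2-methylbut-3-en-2-ol and BF3·OEt2 in dioxane at rt should put the allyl cation on C3 and C5. No new compound is made on the way.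

## Further compounds

F1 | step 8 | (2E)-3-(dimethylamino)-1-[2-hydroxy-4,6-bis(methoxymethoxy)-3,5-bis(3-methylbut-2-en-1-yl)phenyl]prop-2-en-1-one | CN(C)/C=C/C(=O)c1c(O)c(CC=C(C)C)c(OCOC)c(CC=C(C)C)c1OCOC
F2 | step 8 | 5,7-bis(methoxymethoxy)-6,8-bis(3-methylbut-2-en-1-yl)-4H-chromen-4-one | CC(C)=CCc1c(OCOC)c(CC=C(C)C)c2occc(=O)c2c1OCOC
F3 | step 8 | 4-bromo-1,2-bis(methoxymethoxy)benzene | COCOc1ccc(Br)cc1OCOC
F4 | step 8 | [3,4-bis(methoxymethoxy)phenyl]boronic acid | COCOc1ccc(B(O)O)cc1OCOC
F5 | step 6 | triethyl{[(1R)-1-[3,4-bis(methoxymethoxy)phenyl]prop-2-en-1-yl]oxy}silane | C=C[C@H](c1ccc(OCOC)c(OCOC)c1)O[Si](CC)(CC)CC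
F6 | step 6 | (1R)-1-[3,4-bis(methoxymethoxy)phenyl]prop-2-en-1-ol | C=C[C@H](c1ccc(OCOC)c(OCOC)c1)O
F7 | step 9 | (2S)-2-[3,4-bis(trimethylsilyloxy)phenyl]-6,8-bis(3-methylbut-2-en-1-yl)-5,7-bis(trimethylsilyloxy)-2,3-dihydro-4H-chromen-4-one | CC(C)=CCc1c(O[Si](C)(C)C)c(CC=C(C)C)c2c(c1O[Si](C)(C)C)C(=O)C[C@@H](c1ccc(O[Si](C)(C)C)c(O[Si](C)(C)C)c1)O2
F0 | step 1 | none | none
A1 | alternative 1 | (2S)-2-(2,2-diphenyl-1,3-benzodioxol-5-yl)-5,7-dihydroxy-2,3-dihydro-4H-chromen-4-one | Oc1cc2c(c(O)c1)C(=O)C[C@@H](c1ccc3OC(c4ccccc4)(c4ccccc4)Oc3c1)O2
A2 | alternative 1 | (2S)-2-(2,2-diphenyl-1,3-benzodioxol-5-yl)-5,7-bis[(2-methylbut-3-en-2-yl)oxy]-2,3-dihydro-4H-chromen-4-one | C=CC(C)(C)Oc1cc2c(c(OC(C)(C)C=C)c1)C(=O)C[C@@H](c1ccc3OC(c4ccccc4)(c4ccccc4)Oc3c1)O2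
A3 | alternative 1 | (2S)-2-(2,2-diphenyl-1,3-benzodioxol-5-yl)-5,7-dihydroxy-6,8-bis(3-methylbut-2-en-1-yl)-2,3-dihydro-4H-chromen-4-one | CC(C)=CCc1c(O)c(CC=C(C)C)c2c(c1O)C(=O)C[C@@H](c1ccc3OC(c4ccccc4)(c4ccccc4)Oc3c1)O2
A4 | alternative 2 | rac-2-[3,4-bis(tert-butyldimethylsilyloxy)phenyl]-5,7-bis(tert-butyldimethylsilyloxy)-6,8-bis(3-methylbut-2-en-1-yl)-4H-1,3-benzodioxin-4-one | O=C1OC(c2ccc(O[Si](C)(C)C(C)(C)C)c(O[Si](C)(C)C(C)(C)C)c2)Oc2c(CC=C(C)C)c(O[Si](C)(C)C(C)(C)C)c(CC=C(C)C)c(O[Si](C)(C)C(C)(C)C)c21
A5 | alternative 2 | rac-2-[3,4-bis(tert-butyldimethylsilyloxy)phenyl]-5,7-bis(tert-butyldimethylsilyloxy)-4-methylidene-6,8-bis(3-methylbut-2-en-1-yl)-4H-1,3-benzodioxine | C=C1OC(c2ccc(O[Si](C)(C)C(C)(C)C)c(O[Si](C)(C)C(C)(C)C)c2)Oc2c(CC=C(C)C)c(O[Si](C)(C)C(C)(C)C)c(CC=C(C)C)c(O[Si](C)(C)C(C)(C)C)c21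
A6 | alternative 2 | (2S)-2-[3,4-bis(tert-butyldimethylsilyloxy)phenyl]-5,7-bis(tert-butyldimethylsilyloxy)-6,8-bis(3-methylbut-2-en-1-yl)-2,3-dihydro-4H-chromen-4-one | CC(C)=CCc1c(O[Si](C)(C)C(C)(C)C)c(CC=C(C)C)c2c(c1O[Si](C)(C)C(C)(C)C)C(=O)C[C@@H](c1ccc(O[Si](C)(C)C(C)(C)C)c(O[Si](C)(C)C(C)(C)C)c1)O2
A7 | alternative 3 | methyl 4-{(2S)-2-[3,4-bis(methoxymethoxy)phenyl]-4-oxo-3,4-dihydro-2H-pyran-6-yl}-7-methyl-2-(3-methylbut-2-en-1-yl)-3-oxooct-6-enoate (mixture of epimers at chain C2 and C4) | COC(=O)C(CC=C(C)C)C(=O)C(CC=C(C)C)C1=CC(=O)C[C@@H](c2ccc(OCOC)c(OCOC)c2)O1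
A8 | alternative 3 | (2S)-2-[3,4-bis(methoxymethoxy)phenyl]-5,7-dihydroxy-6,8-bis(3-methylbut-2-en-1-yl)-2,3-dihydro-4H-chromen-4-one | CC(C)=CCc1c(O)c(CC=C(C)C)c2c(c1O)C(=O)C[C@@H](c1ccc(OCOC)c(OCOC)c1)O2
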